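**Plan**

1. Numbering used throughout: C1 allyl-bearing bridgehead, C2=C3(OMe), C4 carbinol, C5 second bridgehead, C6 CH–aryl, C7 CH–CH3, C8 bridging C=O. The retrosynthesis first returns C4–OH to C4=O, then cuts C1–C7 and C5–C6 together, which opens the cyclopentanone ring C1–C8–C5–C6–C7.
2. Enabling feature: the six-membered ring C8–C1–C2–C3–C4–C5 carries oxygen at C8, C3 and C4, so it is a dearomatised 2-allyl-4,5-dimethoxyphenol. Its quinone-monoketal cation is electrophilic at C1 and an enol ether at C5, the two carbons flanking C8, so a two-carbon alkene can bridge them.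
3. Forward order: O-allylation and Claisen rearrangement of 3,4-dimethoxyphenol, then oxidative ketalisation, complete the achiral six-membered ring. (Z)-Methylisoeugenol comes from a Suzuki coupling. A cationic [5+2] union then closes the five-membered ring and the bicycle, and reduction at C4 ends the route.
4. Stereochemistry: C1 (absolute) from a chiral counteranion paired with the planar cation; C7 from the (Z)-alkene geometry in the compact aryl-over-ring approach; C6 from closure of the benzylic cation trans to methyl; C5 from the bridge; C4 from substrate-controlled hydride delivery.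

Key step: step 5

Assumption (remark on the chemistry): the compact approach with the aryl group over the cationic ring, known for propenylbenzenes with this cation class, is taken to hold for the (Z)-alkene, so that its geometry places the C7 methyl trans to the allyl group. Compounds 6 and 7 are taken as commercial.

**Step 1**
Reactants: 1 3,4-dimethoxyphenol; 2 allyl bromide
Product: 3 4-(allyloxy)-1,2-dimethoxybenzene
Conditions: K2CO3, acetone, reflux
Reagents that add atoms: none
Why: Williamson ether synthesis, SN2 attack of the phenoxide on the primary allylic bromide; no stereocenter is formed.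

**Step 2**
Reactants: 3 4-(allyloxy)-1,2-dimethoxybenzene
Product: 4 2-allyl-4,5-dimethoxyphenol
Conditions: N,N-diethylaniline, 200 °C
Reagents that add atoms: none
Why: Aromatic Claisen rearrangement ([3,3]) to the free ortho carbon that is not flanked by a methoxy group, followed by tautomerisation to the phenol.

**Step 3**
Reactants: 4 2-allyl-4,5-dimethoxyphenol
Product: 5 2-allyl-4,4,5-trimethoxycyclohexa-2,5-dien-1-one
Conditions: PhI(OAc)2, MeOH, 0 °C
Reagents that add atoms: methanol, SMILES CO
Why: Oxidative dearomatisation of a para-methoxyphenol by the hypervalent iodine reagent, with methanol trapping the phenoxonium ion at the methoxy-bearing para carbon to give the p-quinone monoketal; the allyl group is inert.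

**Step 4**
Reactants: 6 4-bromo-1,2-dimethoxybenzene; 7 (Z)-prop-1-en-1-ylboronic acid
Product: 8 (Z)-1,2-dimethoxy-4-(prop-1-en-1-yl)benzene
Conditions: Pd(PPh3)4 (cat.), K2CO3, DME–H2O, 80 °C
Reagents that add atoms: none
Why: Suzuki–Miyaura coupling, in which transmetalation and reductive elimination proceed with retention of the alkenyl geometry, so the (Z)-alkene should be delivered.

**Step 5**
Reactants: 5 2-allyl-4,4,5-trimethoxycyclohexa-2,5-dien-1-one; 8 (Z)-1,2-dimethoxy-4-(prop-1-en-1-yl)benzene
Product: 11 (1R,5R,6S,7S)-1-allyl-6-(3,4-dimethoxyphenyl)-3-methoxy-7-methylbicyclo[3.2.1]oct-2-ene-4,8-dione, via quinone-ketal cation 9 (not isolated), via bicyclic dimethyl ketal 10 (not isolated)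
Conditions: confined chiral imidodiphosphorimidate Brønsted acid (IDPi, 5 mol%, the antipode that leads to the (1R) series), CH2Cl2, −78 to −20 °C; then 1 M HCl, THF–H2O, 0 °C
Reagents that add atoms: water, SMILES O
Why: Proposed new method: the chiral acid ionises ketal 5 to cation 9, held as a contact ion pair with the confined anion; the β-carbon of alkene 8 adds to the allyl-bearing terminus C1 (the electrophilic β-position of the unsaturated oxocarbenium), the veratryl cation formed at C6 is captured by the enol-ether carbon C5, and methanol returns at C4 to give ketal 10 and free the acid, before aqueous acid hydrolyses 10 to 11. The closest known reactions are the acid-promoted cationic [5+2] cycloaddition of p-quinone monoketals with propenylbenzenes under achiral acids, and the control of oxocarbenium and styrene-derived cations by confined imidodiphosphorimidate counteranions; only their combination is new. The cyclopentanone ring C1–C8–C5–C6–C7 closes by the intermolecular C1–C7 bond followed by a five-membered exo-trig-type attack of C5 on the benzylic cation, a formal [3+2] across C1–C8–C5 that also completes the seven-membered perimeter of the [5+2]. C1 is set by the anion shielding one face of the planar cation; C7 follows from the compact approach with the aryl group over the cationic ring, which for the (Z)-alkene turns the methyl toward C2 (endo, trans to allyl); C6 is set when the cation closes from its A(1,3)-relaxed rotamer with aryl trans to methyl (exo); C5 is fixed by the bridge. The step needs C- over O-capture and trans over cis closure, which should be secured because closure through the carbonyl oxygen and cis closure are reversible for a veratryl cation under the acid while the trans C-closed ketone is the more stable isomer; capture by the allyl double bond should be held back by the far higher nucleophilicity of the enol-ether carbon and by the short time at low temperature.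

**Step 6**
Reactants: 11 (1R,5R,6S,7S)-1-allyl-6-(3,4-dimethoxyphenyl)-3-methoxy-7-methylbicyclo[3.2.1]oct-2-ene-4,8-dione
Product: 12 (1R,4R,5S,6S,7S)-1-allyl-6-(3,4-dimethoxyphenyl)-4-hydroxy-3-methoxy-7-methylbicyclo[3.2.1]oct-2-en-8-one
Conditions: NaBH4 (1 equiv), CeCl3·7H2O, MeOH, −78 °C; aq. NH4Cl quench
Reagents that add atoms: none
Why: Luche 1,2-reduction of the α-methoxy enone carbonyl C4, which chelates CeCl3 with the neighbouring methoxy oxygen and should react before the hindered bridging C8 ketone; hydride should enter axially from the face of the one-carbon bridge, away from the C6–C7 bridge, giving the equatorial (4R) alcohol syn to that bridge.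

**Compound list**

1 | 3,4-dimethoxyphenol | COc1ccc(O)cc1OC | starting material
2 | allyl bromide | C=CCBr | starting material
3 | 4-(allyloxy)-1,2-dimethoxybenzene | C=CCOc1ccc(OC)c(OC)c1 | intermediate
4 | 2-allyl-4,5-dimethoxyphenol | C=CCc1cc(OC)c(OC)cc1O | intermediate
5 | 2-allyl-4,4,5-trimethoxycyclohexa-2,5-dien-1-one | C=CCC1=CC(OC)(OC)C(OC)=CC1=O | intermediate
6 | 4-bromo-1,2-dimethoxybenzene | COc1ccc(Br)cc1OC | starting material
7 | (Z)-prop-1-en-1-ylboronic acid | C/C=C\B(O)O | starting material
8 | (Z)-1,2-dimethoxy-4-(prop-1-en-1-yl)benzene | C/C=C\c1ccc(OC)c(OC)c1 | intermediate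
9 | (5-allyl-2-methoxy-4-oxocyclohexa-2,5-dien-1-ylidene)methyloxonium ion (quinone-ketal cation) | C=CCC1=CC(=[O+]C)C(OC)=CC1=O | intermediate
10 | (1R,5R,6S,7S)-1-allyl-6-(3,4-dimethoxyphenyl)-3,4,4-trimethoxy-7-methylbicyclo[3.2.1]oct-2-en-8-one (bicyclic dimethyl ketal) | C=CC[C@@]12C=C(OC)C(OC)(OC)[C@@H](C1=O)[C@@H](c1ccc(OC)c(OC)c1)[C@@H]2C | intermediate
11 | (1R,5R,6S,7S)-1-allyl-6-(3,4-dimethoxyphenyl)-3-methoxy-7-methylbicyclo[3.2.1]oct-2-ene-4,8-dione | C=CC[C@@]12C=C(OC)C(=O)[C@@H](C1=O)[C@@H](c1ccc(OC)c(OC)c1)[C@@H]2C | intermediate
12 | (1R,4R,5S,6S,7S)-1-allyl-6-(3,4-dimethoxyphenyl)-4-hydroxy-3-methoxy-7-methylbicyclo[3.2.1]oct-2-en-8-one | C=CC[C@@]12C=C(OC)[C@H](O)[C@@H](C1=O)[C@@H](c1ccc(OC)c(OC)c1)[C@@H]2C | target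

**Step count and risks**

Total steps: 6. Longest linear sequence: 5 (steps 1, 2, 3, 5, 6).

Steps most likely to fail:

1. Step 5. The counteranion may not discriminate the two faces of the planar cation well enough. The benzylic cation may also be diverted, by closure through the carbonyl oxygen without return or by capture at the allyl double bond, and the acid may isomerise the (Z)-alkene before it reacts. Fallback, setting out from 5 and 8: the known achiral variant of the union (catalytic HNTf2 or TMSOTf, CH2Cl2, −78 to 0 °C, then aqueous acid) should give the racemic diketone F1 in the same relative configuration. Reduction with NaBH4 and CeCl3·7H2O as in step 6 should give the racemic alcohol F2. Preparative chromatography of F2 on a chiral stationary phase (amylose tris(3,5-dimethylphenylcarbamate)) separates the enantiomers, and the route is rejoined at 12.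

2. Step 6. Hydride may be delivered to the wrong face of C4, or compete at the bridging C8 carbonyl. Fallback, setting out from 11: the C4-epimeric alcohol F3 is separated from the reduction mixture and inverted by a Mitsunobu reaction (4-nitrobenzoic acid, PPh3, DIAD, THF, 0 °C) to the (4R) 4-nitrobenzoate F4. Mild methanolysis (K2CO3, MeOH, 0 °C, short contact to avoid retro-aldol opening) returns to 12.

3. Step 4. The (Z)-geometry may erode during the coupling or on purification. Fallback, setting out from 6: Sonogashira coupling with propyne (PdCl2(PPh3)2, CuI, Et3N, THF) should give the alkyne 1,2-dimethoxy-4-(prop-1-yn-1-yl)benzene F5. cis-Selective semi-hydrogenation (H2, Pd/CaCO3 poisoned with Pb(OAc)2, quinoline, EtOAc) returns to 8.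

**Further compounds**

F1 | step 5 | racemic 1-allyl-6-(3,4-dimethoxyphenyl)-3-methoxy-7-methylbicyclo[3.2.1]oct-2-ene-4,8-dione (1:1 mixture of 11 and its enantiomer) | C=CC[C@@]12C=C(OC)C(=O)[C@@H](C1=O)[C@@H](c1ccc(OC)c(OC)c1)[C@@H]2C.C=CC[C@]12C=C(OC)C(=O)[C@H](C1=O)[C@H](c1ccc(OC)c(OC)c1)[C@H]2C
F2 | step 5 | racemic 1-allyl-6-(3,4-dimethoxyphenyl)-4-hydroxy-3-methoxy-7-methylbicyclo[3.2.1]oct-2-en-8-one (1:1 mixture of 12 and its enantiomer) | C=CC[C@@]12C=C(OC)[C@H](O)[C@@H](C1=O)[C@@H](c1ccc(OC)c(OC)c1)[C@@H]2C.C=CC[C@]12C=C(OC)[C@@H](O)[C@H](C1=O)[C@H](c1ccc(OC)c(OC)c1)[C@H]2C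
F3 | step 6 | (1R,4S,5S,6S,7S)-1-allyl-6-(3,4-dimethoxyphenyl)-4-hydroxy-3-methoxy-7-methylbicyclo[3.2.1]oct-2-en-8-one (C4 epimer of 12) | C=CC[C@@]12C=C(OC)[C@@H](O)[C@@H](C1=O)[C@@H](c1ccc(OC)c(OC)c1)[C@@H]2C
F4 | step 6 | 4-nitrobenzoate of 12 at the C4 oxygen, (4R) | C=CC[C@@]12C=C(OC)[C@H](OC(=O)c3ccc(cc3)[N+](=O)[O-])[C@@H](C1=O)[C@@H](c1ccc(OC)c(OC)c1)[C@@H]2C
F5 | step 4 | 1,2-dimethoxy-4-(prop-1-yn-1-yl)benzene | CC#Cc1ccc(OC)c(OC)c1
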